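The oxirane fused to the seven-membered ring is read as an oxidised trisubstituted olefin: its two carbons, the methyl-bearing C8 and the C9 methine (locants as in the remark below), are joined by ring-closing metathesis. The precursor is a fully functionalised cyclopentane whose trans arms on the quaternary C1 (a 1-silyloxyallyl group) and on C5 (a 1-hydroxy-3-methylbut-3-enyl group) end in the two olefins; one operation closes the cycloheptene of the trans-hydroazulene. The free homoallylic C6 hydroxyl then delivers the epoxide oxygen to the α face. The cyclopentane is assembled from (R)-4-hydroxycyclopentenone by a conjugate addition–aldol coupling.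

Key step: step 13

Remark: locants follow the carbocycle of the target (C1 quaternary CH3-bearing ring-fusion carbon, C2 acetoxy carbon, C3, C4 isopropyl carbinol, C5 ring-fusion CH, C6 aroyloxy carbon, C7, C8 methyl-bearing carbon, C9, C10 carbinol); β is the face of the C1 methyl group and α the opposite face; (R)-4-hydroxycyclopent-2-en-1-one is taken as a catalogue chemical.

Step 1
Reactants: 1 (R)-4-hydroxycyclopent-2-en-1-one; 2 chlorotriethylsilane
Product: 3 (R)-4-(triethylsilyloxy)cyclopent-2-en-1-one
Conditions: Et3SiCl, imidazole, CH2Cl2, 0 °C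
Reagents that add atoms: chlorotriethylsilane, CC[Si](Cl)(CC)CC
Why: Imidazole-promoted silyl ether formation protects the carbinol that later becomes C4 without touching the stereocentre, and the TES group is chosen because it can be removed later in the presence of a TBS ether.

Step 2
Reactants: 3 (R)-4-(triethylsilyloxy)cyclopent-2-en-1-one; 4 iodine
Product: 5 (R)-2-iodo-4-(triethylsilyloxy)cyclopent-2-en-1-one
Conditions: I2, pyridine, CH2Cl2, 0 °C to rt
Reagents that add atoms: iodine, II
Why: α-Iodination of the enone by pyridine addition, iodination of the enolate and elimination (Baylis–Hillman-type sequence) is standard for 4-silyloxycyclopentenones and leaves the stereocentre unchanged.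

Step 3
Reactants: 5 (R)-2-iodo-4-(triethylsilyloxy)cyclopent-2-en-1-one; 6 tetramethylstannane
Product: 7 (R)-2-methyl-4-(triethylsilyloxy)cyclopent-2-en-1-one
Conditions: Me4Sn, Pd2(dba)3 (cat.), AsPh3, CuI, NMP, 60 °C
Reagents that add atoms: tetramethylstannane, C[Sn](C)(C)C
Why: Stille cross-coupling of the α-iodoenone installs the methyl group that becomes the C1 methyl.

Step 4
Reactants: 7 (R)-2-methyl-4-(triethylsilyloxy)cyclopent-2-en-1-one; 8 (2-methylprop-1-en-1-yl)magnesium bromide; 9 acrolein
Product: 11 (2S,3R,4R)-2-[(1S)-1-hydroxyprop-2-enyl]-2-methyl-3-(2-methylprop-1-enyl)-4-(triethylsilyloxy)cyclopentan-1-one, via bromomagnesium enolate 10 (not isolated)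
Conditions: alkenylMgBr, CuBr·SMe2 (cat.), THF, −78 to −40 °C; then acrolein, −78 °C; aq. NH4Cl
Reagents that add atoms: (2-methylprop-1-en-1-yl)magnesium bromide, CC(C)=C[Mg]Br; acrolein, C=CC=O
Why: Copper-catalysed conjugate addition of the alkenyl Grignard reagent anti to the 4α-silyloxy group sets C5, and the regiodefined magnesium enolate then adds to acrolein (tandem conjugate addition–aldol three-component coupling) on the face anti to the new 5β substituent through a Zimmerman–Traxler chair with the vinyl group equatorial, which should set the quaternary C1 (methyl β) and C10 (S).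

Step 5
Reactants: 11 aldol adduct; 12 tert-butyldimethylsilyl trifluoromethanesulfonate
Product: 13 10-O-TBS ether of 11
Conditions: TBSOTf, 2,6-lutidine, CH2Cl2, −78 to −20 °C
Reagents that add atoms: tert-butyldimethylsilyl trifluoromethanesulfonate, CC(C)(C)[Si](C)(C)OS(=O)(=O)C(F)(F)F
Why: Silyl triflate silylation of the hindered neopentylic carbinol stops retro-aldol cleavage, is orthogonal to the TES ether and later shields the β face of the C8=C9 olefin.

Step 6
Reactants: 13 10-O-TBS ether of 11
Product: 14 4α-hydroxy ketone (13 without the TES group)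
Conditions: HF·pyridine, pyridine, THF, 0 °C
Reagents that add atoms: none
Why: Buffered fluoride desilylation should cleave the unhindered secondary TES ether much faster than the neopentylic TBS ether and is mild enough to avoid β-elimination of the β-hydroxy ketone (selective desilylation).

Step 7
Reactants: 14 4α-hydroxy ketone
Product: 15 2β,4α-diol (C2 hydroxyl cis to the C1 methyl)
Conditions: Me4NBH(OAc)3, MeCN/AcOH, −30 to −20 °C
Reagents that add atoms: none
Why: Evans–Saksena hydroxyl-directed reduction, in which the alkoxyborohydride formed on the 4α-oxygen delivers hydride intramolecularly to the α face of the C2 ketone, should give the 2β-alcohol (trans-1,3-diol).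

Step 8
Reactants: 15 2β,4α-diol
Product: 16 2β-hydroxy-4-ketone
Conditions: TEMPO (cat.), PhI(OAc)2, CH2Cl2, rt
Reagents that add atoms: none
Why: Oxoammonium (TEMPO) oxidation is sterically discriminating, so the ordinary secondary C4 alcohol should be oxidised while the neopentylic C2 alcohol next to the quaternary C1 is left.

Step 9
Reactants: 16 2β-hydroxy-4-ketone; 17 isopropylmagnesium chloride
Product: 18 2β,4β-diol carrying the 4α-isopropyl group
Conditions: iPrMgCl, CeCl3 (excess of each), THF, −78 to −40 °C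
Reagents that add atoms: isopropylmagnesium chloride, CC(C)[Mg]Cl
Why: Organocerium 1,2-addition suppresses enolisation and retro-aldol cleavage, and the nucleophile should enter the α face anti to the adjacent 5β side chain, giving the 4β tertiary alcohol.

Step 10
Reactants: 18 2β,4β-diol; 19 acetic anhydride
Product: 20 2β-acetate of 18
Conditions: Ac2O, pyridine, DMAP (cat.), CH2Cl2, rt
Reagents that add atoms: acetic anhydride, CC(=O)OC(C)=O
Why: DMAP-catalysed acylation takes the secondary C2 hydroxyl while the tertiary C4 hydroxyl remains free.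

Step 11
Reactants: 20 2β-acetate; 21 ozone
Product: 23 5β-carbaldehyde (C6 aldehyde), via secondary ozonide 22 (not isolated)
Conditions: O3 (1 equiv, Sudan Red end point), CH2Cl2, −78 °C; then Me2S, −78 °C to rt
Reagents that add atoms: ozone, [O-][O+]=O
Why: Ozonolysis with one equivalent of ozone should cleave the electron-rich trisubstituted isobutenyl olefin in preference to the monosubstituted vinyl group, which is deactivated and shielded by the allylic silyloxy group, and reductive work-up gives the aldehyde.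

Step 12
Reactants: 23 C6 aldehyde; 24 3-bromo-2-methylprop-1-ene
Product: 25 diene with the (6S)-1-hydroxy-3-methylbut-3-enyl arm on C5
Conditions: In powder, THF/H2O, rt
Reagents that add atoms: 3-bromo-2-methylprop-1-ene, C=C(C)CBr
Why: Indium-mediated Barbier allylation in aqueous THF tolerates acetate, silyl ether and free hydroxyl, and In(III) chelation between the cis-disposed 4β-hydroxyl and the aldehyde oxygen exposes the carbonyl face anti to C1, so that the 1,3-anti (6S) carbinol is expected (chelation-controlled addition).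

Step 13
Reactants: 25 diene
Product: 26 2β-acetoxy-10β-(tert-butyldimethylsilyloxy)dauc-8-ene-4β,6α-diol (trans-fused hydroazulene)
Conditions: Hoveyda–Grubbs II (10 mol %), toluene (2 mM), 80 °C
Reagents that add atoms: none
Why: Ring-closing olefin metathesis by the metallacyclobutane (Chauvin) mechanism: the ruthenium alkylidene loads on the monosubstituted C9 vinyl group, adds across the 1,1-disubstituted C8 isopropenyl group and cycloreverts, releasing ethylene and forming the C8=C9 bond. The closest known reaction type is RCM to trisubstituted cycloheptenes fused to cyclopentanes (hydroazulene terpenoids) with second-generation ruthenium catalysts. The seven-membered carbocycle C5–C6–C7–C8–C9–C10–C1 is closed by metathesis cyclisation of a 1,8-diene; the ring size enforces the Z olefin and the trans ring fusion is inherited from the trans arms on C1 and C5. No stereocentre is created here; the step delivers the olefin on which the next step sets C8 and C9 under control of the 6α-hydroxyl. The step needs cyclisation to win over oligomerisation and olefin migration: the quaternary C1 and the fully substituted C4 flanking C5 press the two arms together, both olefins are poor partners for homodimerisation, and high dilution supports closure. Free secondary and tertiary hydroxyls, the acetate and the silyl ether are tolerated by the catalyst.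

Step 14
Reactants: 26 cycloheptene; 27 tert-butyl hydroperoxide
Product: 28 8α,9α-epoxide of 26
Conditions: VO(acac)2 (cat.), t-BuOOH, CH2Cl2, 0 °C to rt
Reagents that add atoms: tert-butyl hydroperoxide, CC(C)(C)OO
Why: Vanadium-catalysed hydroxyl-directed epoxidation of the homoallylic alcohol should deliver oxygen syn to the 6α-hydroxyl, reinforced by the 10β-silyloxy group and the 1β-methyl group that shield the β face, which sets C8 and C9.

Step 15
Reactants: 28 epoxy alcohol; 29 4-methoxybenzoyl chloride
Product: 30 6-O-(4-methoxybenzoyl) derivative of 28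
Conditions: 4-MeOC6H4COCl, Et3N, DMAP, CH2Cl2, rt
Reagents that add atoms: 4-methoxybenzoyl chloride, COc1ccc(C(Cl)=O)cc1
Why: DMAP-catalysed acylation takes the only free secondary hydroxyl, while the tertiary C4 hydroxyl and the epoxide are inert under these conditions.

Step 16
Reactants: 30 silyl ether
Product: 31 CNP0371526.1 (target)
Conditions: HF·pyridine, pyridine, THF, 0 °C to rt
Reagents that add atoms: none
Why: Buffered fluoride desilylation frees the C10 hydroxyl under conditions that are expected to spare the trisubstituted epoxide and both esters and to avoid acyl migration.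

Compound list
1 | (R)-4-hydroxycyclopent-2-en-1-one | O=C1C=C[C@H](O)C1 | starting material
2 | chlorotriethylsilane | CC[Si](Cl)(CC)CC | starting material
3 | (R)-4-(triethylsilyloxy)cyclopent-2-en-1-one | O=C1C=C[C@H](O[Si](CC)(CC)CC)C1 | intermediate
4 | iodine | II | starting material
5 | (R)-2-iodo-4-(triethylsilyloxy)cyclopent-2-en-1-one | O=C1C(I)=C[C@H](O[Si](CC)(CC)CC)C1 | intermediate
6 | tetramethylstannane | C[Sn](C)(C)C | starting material
7 | (R)-2-methyl-4-(triethylsilyloxy)cyclopent-2-en-1-one (its ring carbons become C2, C1, C5, C4, C3) | O=C1C(C)=C[C@H](O[Si](CC)(CC)CC)C1 | intermediate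
8 | (2-methylprop-1-en-1-yl)magnesium bromide | CC(C)=C[Mg]Br | starting material
9 | acrolein | C=CC=O | starting material
10 | bromomagnesium C1=C2 enolate of (3R,4R)-2-methyl-3-(2-methylprop-1-enyl)-4-(triethylsilyloxy)cyclopentanone (5β-alkenyl trans to 4α-OTES) | CC1=C(O[Mg]Br)C[C@@H](O[Si](CC)(CC)CC)[C@@H]1C=C(C)C | intermediate (not isolated)
11 | (2S,3R,4R)-2-[(1S)-1-hydroxyprop-2-enyl]-2-methyl-3-(2-methylprop-1-enyl)-4-(triethylsilyloxy)cyclopentan-1-one (C2 ketone; 1β-CH3; 1α-CH(OH)CH=CH2 with 10S; 5β-alkenyl; 4α-OTES) | C=C[C@H](O)[C@@]1(C)C(=O)C[C@@H](O[Si](CC)(CC)CC)[C@@H]1C=C(C)C | intermediate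
12 | tert-butyldimethylsilyl trifluoromethanesulfonate | CC(C)(C)[Si](C)(C)OS(=O)(=O)C(F)(F)F | starting material
13 | 10-O-TBS ether of 11 | C=C[C@H](O[Si](C)(C)C(C)(C)C)[C@@]1(C)C(=O)C[C@@H](O[Si](CC)(CC)CC)[C@@H]1C=C(C)C | intermediate
14 | 4α-hydroxy ketone (13 with free C4 hydroxyl) | C=C[C@H](O[Si](C)(C)C(C)(C)C)[C@@]1(C)C(=O)C[C@@H](O)[C@@H]1C=C(C)C | intermediate
15 | 2β,4α-diol (C2 hydroxyl cis to the C1 methyl, trans to the C4 hydroxyl) | C=C[C@H](O[Si](C)(C)C(C)(C)C)[C@@]1(C)[C@H](O)C[C@@H](O)[C@@H]1C=C(C)C | intermediate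
16 | 2β-hydroxy-4-ketone | C=C[C@H](O[Si](C)(C)C(C)(C)C)[C@@]1(C)[C@H](O)CC(=O)[C@@H]1C=C(C)C | intermediate
17 | isopropylmagnesium chloride | CC(C)[Mg]Cl | starting material
18 | 2β,4β-diol with 4α-isopropyl (tertiary C4 carbinol) | C=C[C@H](O[Si](C)(C)C(C)(C)C)[C@@]1(C)[C@H](O)C[C@@](O)(C(C)C)[C@@H]1C=C(C)C | intermediate
19 | acetic anhydride | CC(=O)OC(C)=O | starting material
20 | 2β-acetate of 18 | C=C[C@H](O[Si](C)(C)C(C)(C)C)[C@@]1(C)[C@H](OC(C)=O)C[C@@](O)(C(C)C)[C@@H]1C=C(C)C | intermediate
21 | ozone | [O-][O+]=O | starting material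
22 | secondary ozonide of 20 (3,3-dimethyl-1,2,4-trioxolan-5-yl group on C5) | C=C[C@H](O[Si](C)(C)C(C)(C)C)[C@@]1(C)[C@H](OC(C)=O)C[C@@](O)(C(C)C)[C@@H]1C2OOC(C)(C)O2 | intermediate (not isolated)
23 | 5β-carbaldehyde (C6 aldehyde) with 2β-OAc, 4β-OH, 4α-iPr, 1α-[(1S)-1-(TBSO)allyl] | C=C[C@H](O[Si](C)(C)C(C)(C)C)[C@@]1(C)[C@H](OC(C)=O)C[C@@](O)(C(C)C)[C@@H]1C=O | intermediate
24 | 3-bromo-2-methylprop-1-ene | C=C(C)CBr | starting material
25 | metathesis diene: 23 with the aldehyde converted into the (1S)-1-hydroxy-3-methylbut-3-enyl arm (6S) | C=C[C@H](O[Si](C)(C)C(C)(C)C)[C@@]1(C)[C@H](OC(C)=O)C[C@@](O)(C(C)C)[C@@H]1[C@@H](O)CC(C)=C | intermediate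
26 | 2β-acetoxy-10β-(tert-butyldimethylsilyloxy)dauc-8-ene-4β,6α-diol (1β-CH3, 5α-H, trans-fused) | O[C@H]1CC(C)=C[C@H](O[Si](C)(C)C(C)(C)C)[C@]2(C)[C@@H]1[C@](O)(C(C)C)C[C@H]2OC(C)=O | intermediate
27 | tert-butyl hydroperoxide | CC(C)(C)OO | starting material
28 | 8α,9α-epoxide of 26 | O[C@H]1C[C@@]2(C)O[C@H]2[C@H](O[Si](C)(C)C(C)(C)C)[C@]2(C)[C@@H]1[C@](O)(C(C)C)C[C@H]2OC(C)=O | intermediate
29 | 4-methoxybenzoyl chloride | COc1ccc(C(Cl)=O)cc1 | starting material
30 | 6-O-(4-methoxybenzoyl) derivative of 28 | COc1ccc(C(=O)O[C@H]2C[C@@]3(C)O[C@H]3[C@H](O[Si](C)(C)C(C)(C)C)[C@]3(C)[C@@H]2[C@](O)(C(C)C)C[C@H]3OC(C)=O)cc1 | intermediate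
31 | CNP0371526.1: 2β-acetoxy-8α,9α-epoxy-4β,10β-dihydroxy-6α-(4-methoxybenzoyloxy)daucane | COc1ccc(C(=O)O[C@H]2C[C@@]3(C)O[C@H]3[C@H](O)[C@]3(C)[C@@H]2[C@](O)(C(C)C)C[C@H]3OC(C)=O)cc1 | target

Total step count: 16. Longest linear sequence: 16 steps (from 1).

Steps most likely to fail

Step 4. The tetrasubstituted enolate and the small vinyl substituent of acrolein may give poor facial discrimination at the aldehyde, so that both C10 epimers form (retro-aldol on warming would worsen this). Fallback: C10 is set after ring closure by cyclic control. It sets out from 11 taken on as the C10-epimer mixture; steps 5 to 13 do not depend on C10 and give the metathesis product as the C10-epimer mixture F1. F1 is acylated with 29 to the anisoate mixture F2, desilylated (HF·pyridine) to the allylic alcohols F3 and oxidised (Dess–Martin periodinane) to the single cycloheptenone F4. Luche reduction, with hydride entering anti to the angular 1β-methyl group, should give the 10β-alcohol F5, which is silylated (TESOTf, 2,6-lutidine) to the TES ether F6 and epoxidised with mCPBA anti to the allylic silyloxy group to the epoxide F7. Buffered HF·pyridine then returns to the route at 31.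

Step 8. The oxoammonium oxidant may fail to tell the two secondary hydroxyls apart, or may over-oxidise to the 1,3-diketone. Fallback: the two sites are distinguished by silylation instead of oxidation. It sets out from 15: the unhindered 4α-hydroxyl is silylated selectively (Et3SiCl, imidazole, −20 °C) to the mono-TES ether F8, the 2β-hydroxyl is acetylated (Ac2O, DMAP) to the acetate F9, the TES group is removed (HF·pyridine) to the alcohol F10 and this is oxidised (Dess–Martin periodinane) to the β-acetoxy ketone F11. Organocerium addition of 17 at −78 °C, where the ketone reacts before the ester, returns to the route at 20.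

Step 13. Initiation at the hindered allylic silyloxy vinyl group and at the 1,1-disubstituted olefin may be slow, so that oligomerisation or double-bond migration competes with ring closure. Fallback: the same C8–C9 bond is made by reductive carbonyl coupling. It sets out from 25: acylation with 29 gives the anisoate diene F12, exhaustive ozonolysis (O3; Me2S) the keto aldehyde F13, and SmI2-mediated intramolecular pinacol coupling (THF, t-BuOH, −78 °C) the cis-8,9-diol F14. Thiocarbonyldiimidazole converts this into the cyclic thiocarbonate F15, and Corey–Winter fragmentation with trimethyl phosphite gives the cycloheptene F16. Epoxidation with mCPBA anti to the 10β-silyloxy group returns to the route at 30.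

Further compounds
F1 | step 4 | C10-epimer mixture of 26 | O[C@H]1CC(C)=CC(O[Si](C)(C)C(C)(C)C)[C@]2(C)[C@@H]1[C@](O)(C(C)C)C[C@H]2OC(C)=O
F2 | step 4 | 6-O-(4-methoxybenzoyl) derivative of F1 (C10 epimers) | COc1ccc(C(=O)O[C@H]2CC(C)=CC(O[Si](C)(C)C(C)(C)C)[C@]3(C)[C@@H]2[C@](O)(C(C)C)C[C@H]3OC(C)=O)cc1
F3 | step 4 | C10 allylic alcohols from F2 (C10 epimers) | COc1ccc(C(=O)O[C@H]2CC(C)=CC(O)[C@]3(C)[C@@H]2[C@](O)(C(C)C)C[C@H]3OC(C)=O)cc1
F4 | step 4 | dauc-8-en-10-one with 2β-OAc, 4β-OH, 6α-anisoyloxy | COc1ccc(C(=O)O[C@H]2CC(C)=CC(=O)[C@]3(C)[C@@H]2[C@](O)(C(C)C)C[C@H]3OC(C)=O)cc1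
F5 | step 4 | 10β-alcohol from F4 | COc1ccc(C(=O)O[C@H]2CC(C)=C[C@H](O)[C@]3(C)[C@@H]2[C@](O)(C(C)C)C[C@H]3OC(C)=O)cc1
F6 | step 4 | 10-O-TES ether of F5 | COc1ccc(C(=O)O[C@H]2CC(C)=C[C@H](O[Si](CC)(CC)CC)[C@]3(C)[C@@H]2[C@](O)(C(C)C)C[C@H]3OC(C)=O)cc1
F7 | step 4 | 8α,9α-epoxide of F6 | COc1ccc(C(=O)O[C@H]2C[C@@]3(C)O[C@H]3[C@H](O[Si](CC)(CC)CC)[C@]3(C)[C@@H]2[C@](O)(C(C)C)C[C@H]3OC(C)=O)cc1
F8 | step 8 | 4-O-TES ether of 15 (2β-hydroxyl free) | C=C[C@H](O[Si](C)(C)C(C)(C)C)[C@@]1(C)[C@H](O)C[C@@H](O[Si](CC)(CC)CC)[C@@H]1C=C(C)C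
F9 | step 8 | 2β-acetate of F8 | C=C[C@H](O[Si](C)(C)C(C)(C)C)[C@@]1(C)[C@H](OC(C)=O)C[C@@H](O[Si](CC)(CC)CC)[C@@H]1C=C(C)C
F10 | step 8 | 2β-acetoxy-4α-alcohol | C=C[C@H](O[Si](C)(C)C(C)(C)C)[C@@]1(C)[C@H](OC(C)=O)C[C@@H](O)[C@@H]1C=C(C)C
F11 | step 8 | 2β-acetoxy-4-ketone | C=C[C@H](O[Si](C)(C)C(C)(C)C)[C@@]1(C)[C@H](OC(C)=O)CC(=O)[C@@H]1C=C(C)C
F12 | step 13 | 6-O-(4-methoxybenzoyl) derivative of diene 25 | C=C[C@H](O[Si](C)(C)C(C)(C)C)[C@@]1(C)[C@H](OC(C)=O)C[C@@](O)(C(C)C)[C@@H]1[C@@H](OC(=O)c2ccc(OC)cc2)CC(C)=C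
F13 | step 13 | keto aldehyde (C8 methyl ketone, C9 aldehyde) from F12 | O=C[C@H](O[Si](C)(C)C(C)(C)C)[C@@]1(C)[C@H](OC(C)=O)C[C@@](O)(C(C)C)[C@@H]1[C@@H](OC(=O)c2ccc(OC)cc2)CC(C)=O
F14 | step 13 | cis-8,9-diol from pinacol cyclisation of F13 | COc1ccc(C(=O)O[C@H]2CC(C)(O)C(O)[C@H](O[Si](C)(C)C(C)(C)C)[C@]3(C)[C@@H]2[C@](O)(C(C)C)C[C@H]3OC(C)=O)cc1
F15 | step 13 | 8,9-cyclic thiocarbonate of F14 | COc1ccc(C(=O)O[C@H]2CC3(C)OC(=S)OC3[C@H](O[Si](C)(C)C(C)(C)C)[C@]3(C)[C@@H]2[C@](O)(C(C)C)C[C@H]3OC(C)=O)cc1
F16 | step 13 | 6-O-(4-methoxybenzoyl) derivative of cycloheptene 26 | COc1ccc(C(=O)O[C@H]2CC(C)=C[C@H](O[Si](C)(C)C(C)(C)C)[C@]3(C)[C@@H]2[C@](O)(C(C)C)C[C@H]3OC(C)=O)cc1
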